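**Retrosynthetic overview**
- The strategy rests on ring B (C1 ketone, C2 OH, C4 CH3, C5 OCH3, C6 CH2OAc): it is a 4-methoxy-3,5-dimethylphenol core in which only the methyl group ortho to the ketone carbon (C6) is oxidised.
- The target is traced back, through selective aryl-acetate removal, O-acetylation and O–O reduction, to a cyclic peroxy hemiketal (a 1,2-dioxane ring fused to ring B), the only ring made in the route and a temporary one.
- That peroxide comes from the symmetrical-core benzophenone acetate and O2: the excited C1 carbonyl oxygen takes a hydrogen from the C6 methyl and oxygen closes the ring across the dienol (C6–CH2–O and C1'(OH)–O bonds).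
- The benzophenone, which has four ortho substituents, is made by a bromine–lithium-triggered O-to-C acyl shift of an ortho-bromoaryl 2,6-dimethoxybenzoate. A Lewis-acid Fries rearrangement is avoided because it would endanger the methoxy groups ortho to the new ketone.
- The ester comes from 2,6-dimethoxybenzoyl chloride and 4-methoxy-3,5-dimethylphenol (Dakin oxidation of 3,5-dimethyl-4-methoxybenzaldehyde, then ortho-bromination).

Key step: step 5

Remark on the chemistry: the target has no stereocentre; the hemiketal carbon of the peroxide forms as a racemate and is removed in step 6. Compounds 1 and 5 are taken as purchased.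

**Step 1**
Reactants: 1 3,5-dimethyl-4-methoxybenzaldehyde
Product: 3 4-methoxy-3,5-dimethylphenol, via aryl formate 2 (not isolated)
Conditions: mCPBA, CH2Cl2, 0 °C to rt; aq NaHCO3 wash; then K2CO3 (cat.), MeOH, rt
Reagents that add atoms: mCPBA, OOC(=O)c1cccc(Cl)c1
Why: Dakin-type Baeyer–Villiger oxidation, in which the peracid adds to the aldehyde and the electron-rich para-methoxyaryl group migrates to oxygen to give formate 2, which methanol with catalytic K2CO3 transesterifies to the phenol.

**Step 2**
Reactants: 3 4-methoxy-3,5-dimethylphenol
Product: 4 2-bromo-4-methoxy-3,5-dimethylphenol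
Conditions: NBS (1.0 equiv), i-Pr2NH (cat.), CH2Cl2, 0 °C, dark
Reagents that add atoms: N-bromosuccinimide, O=C1CCC(=O)N1Br
Why: Electrophilic aromatic bromination of a phenol goes ortho to the hydroxyl here because the para position is blocked, and the two ortho positions are equivalent, so one equivalent of NBS should give a single monobromide.

**Step 3**
Reactants: 4 2-bromo-4-methoxy-3,5-dimethylphenol; 5 2,6-dimethoxybenzoyl chloride
Product: 6 2-bromo-4-methoxy-3,5-dimethylphenyl 2,6-dimethoxybenzoate
Conditions: Et3N, DMAP (0.2 equiv), CH2Cl2, 0 °C to reflux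
Reagents that add atoms: none
Why: DMAP-catalysed acylation of the phenol (nucleophilic acyl substitution) should tolerate the hindrance on both partners because the N-acylpyridinium intermediate is highly electrophilic.

**Step 4**
Reactants: 6 2-bromo-4-methoxy-3,5-dimethylphenyl 2,6-dimethoxybenzoate
Product: 9 2-(2,6-dimethoxybenzoyl)-4-methoxy-3,5-dimethylphenyl acetate, via aryllithium 7 (not isolated), via lithium phenoxide 8 (not isolated)
Conditions: n-BuLi (1.05 equiv), THF, −95 °C to −20 °C; then Ac2O (2 equiv), −78 °C to rt
Reagents that add atoms: acetic anhydride, CC(=O)OC(C)=O; n-butyllithium, [Li]CCCC (supplies only the lithium of 7 and 8)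
Why: Bromine–lithium exchange should outpace addition of n-BuLi to the doubly ortho-blocked ester, aryllithium 7 then attacks its own ester carbonyl (anionic Fries-type 1,3 O-to-C acyl shift of an ortho-lithioaryl ester) so that the aroyl group lands on the carbon that carried bromine without any Lewis acid, and phenoxide 8 is acetylated by Ac2O in the same flask.

**Step 5**
Reactants: 9 2-(2,6-dimethoxybenzoyl)-4-methoxy-3,5-dimethylphenyl acetate; 10 dioxygen
Product: 11 1-(2,6-dimethoxyphenyl)-1-hydroxy-5-methoxy-6-methyl-1,4-dihydro-2,3-benzodioxin-8-yl acetate (racemic)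
Conditions: hν (365 nm), O2 (1 atm, slow stream), benzene, 15 °C
Reagents that add atoms: none
Why: Excitation of the diaryl ketone in its long-wavelength n,π* band and intersystem crossing give the triplet, whose carbonyl oxygen takes a hydrogen from the C6 methyl group through a six-membered transition state (1,5-hydrogen transfer), and the 1,4-biradical relaxes to the hydroxy-ortho-quinodimethane (photoenol). Triplet oxygen then adds across the two ends of this dienol, most plausibly stepwise at the biradical or dienol stage, forming the CH2–O and C(OH)–O bonds; the closest known reaction is the photoenolisation of ortho-methylbenzophenones with capture of the dienol by oxygen as a cyclic peroxide. The one new ring, a six-membered 1,2-dioxane fused to ring B, is closed in a formal [4+2] mode with the dienol C(OH)=C1–C6=CH2 as the four-atom partner and O2 as the two-atom partner. The only new stereocentre, the hemiketal carbon, has no controlling element, forms as a racemate and is erased when the peroxide is reduced in step 6. Site selectivity is needed among the C6 methyl, the C4 methyl and the four methoxy groups: only the C6 methyl lies within reach of the carbonyl oxygen for the six-membered transfer, the C4 methyl and C5 methoxy are remote, and the ring A methoxy groups would need a slower seven-membered transfer of a non-benzylic hydrogen. The phenol is carried as its acetate so that excited-state proton transfer from an ortho hydroxyl cannot drain the excited ketone, and the long wavelength keeps the aryl acetate out of a photo-Fries path.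

**Step 6**
Reactants: 11 1-(2,6-dimethoxyphenyl)-1-hydroxy-5-methoxy-6-methyl-1,4-dihydro-2,3-benzodioxin-8-yl acetate
Product: 12 2-(2,6-dimethoxybenzoyl)-3-(hydroxymethyl)-4-methoxy-5-methylphenyl acetate
Conditions: PPh3 (1.1 equiv), CH2Cl2, 0 °C to rt; crude product taken on directly
Reagents that add atoms: none
Why: Triphenylphosphine takes one oxygen atom from the peroxide (phosphine reduction of a peroxide), and the resulting hemiketal opens to the ortho-(hydroxymethyl) ketone, which removes the racemic centre; 12 may rest partly as its cyclic hemiketal tautomer.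

**Step 7**
Reactants: 12 2-(2,6-dimethoxybenzoyl)-3-(hydroxymethyl)-4-methoxy-5-methylphenyl acetate
Product: 13 3-(acetoxymethyl)-2-(2,6-dimethoxybenzoyl)-4-methoxy-5-methylphenyl acetate
Conditions: Ac2O, pyridine, DMAP (cat.), CH2Cl2, 0 °C to rt
Reagents that add atoms: acetic anhydride, CC(=O)OC(C)=O
Why: DMAP-catalysed acetylation of the primary benzylic alcohol, where any cyclic hemiketal tautomer equilibrates through the open form, whose unhindered primary hydroxyl is acylated much faster than a tertiary hemiketal hydroxyl.

**Step 8**
Reactants: 13 3-(acetoxymethyl)-2-(2,6-dimethoxybenzoyl)-4-methoxy-5-methylphenyl acetate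
Product: 14 preacredinone A, [2-(2,6-dimethoxybenzoyl)-3-hydroxy-6-methoxy-5-methylphenyl]methyl acetate
Conditions: pyrrolidine (1.2 equiv), THF, 0 °C
Reagents that add atoms: none
Why: Chemoselective aminolysis, in which the aryl acetate (phenoxide leaving group, further activated by the ortho ketone) should be attacked by the amine far faster than the primary alkyl acetate, and the released phenol is held by a hydrogen bond to the ketone.

**Compound list**
1 | 3,5-dimethyl-4-methoxybenzaldehyde | COc1c(C)cc(C=O)cc1C | starting material
2 | 4-methoxy-3,5-dimethylphenyl formate (not isolated) | COc1c(C)cc(OC=O)cc1C | intermediate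
3 | 4-methoxy-3,5-dimethylphenol | COc1c(C)cc(O)cc1C | intermediate
4 | 2-bromo-4-methoxy-3,5-dimethylphenol | COc1c(C)cc(O)c(Br)c1C | intermediate
5 | 2,6-dimethoxybenzoyl chloride | COc1cccc(OC)c1C(Cl)=O | starting material
6 | 2-bromo-4-methoxy-3,5-dimethylphenyl 2,6-dimethoxybenzoate | COc1c(C)cc(OC(=O)c2c(OC)cccc2OC)c(Br)c1C | intermediate
7 | [2-(2,6-dimethoxybenzoyloxy)-5-methoxy-4,6-dimethylphenyl]lithium (not isolated) | [Li]c1c(C)c(OC)c(C)cc1OC(=O)c1c(OC)cccc1OC | intermediate
8 | lithium 2-(2,6-dimethoxybenzoyl)-4-methoxy-3,5-dimethylphenoxide (not isolated) | [Li]Oc1cc(C)c(OC)c(C)c1C(=O)c1c(OC)cccc1OC | intermediate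
9 | 2-(2,6-dimethoxybenzoyl)-4-methoxy-3,5-dimethylphenyl acetate | CC(=O)Oc1cc(C)c(OC)c(C)c1C(=O)c1c(OC)cccc1OC | intermediate
10 | dioxygen | O=O | starting material
11 | 1-(2,6-dimethoxyphenyl)-1-hydroxy-5-methoxy-6-methyl-1,4-dihydro-2,3-benzodioxin-8-yl acetate (racemic) | CC(=O)Oc1cc(C)c(OC)c2COOC(O)(c3c(OC)cccc3OC)c12 | intermediate
12 | 2-(2,6-dimethoxybenzoyl)-3-(hydroxymethyl)-4-methoxy-5-methylphenyl acetate | CC(=O)Oc1cc(C)c(OC)c(CO)c1C(=O)c1c(OC)cccc1OC | intermediate
13 | 3-(acetoxymethyl)-2-(2,6-dimethoxybenzoyl)-4-methoxy-5-methylphenyl acetate | CC(=O)OCc1c(OC)c(C)cc(OC(C)=O)c1C(=O)c1c(OC)cccc1OC | intermediate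
14 | preacredinone A | COc1cccc(OC)c1C(=O)c1c(O)cc(C)c(OC)c1COC(C)=O | target

**Totals**
Total step count: 8. Longest linear sequence: 8 steps (1 to 14).

**Steps most likely to fail**

Step 5. The crowded dienol may close to a benzocyclobutenol before oxygen captures it, or the peroxide may degrade under continued irradiation. The fallback separates light and oxygen and sets out from 9. Irradiation of 9 (365 nm) in degassed benzene under argon should give the benzocyclobutenol 7-(2,6-dimethoxyphenyl)-7-hydroxy-2-methoxy-3-methylbicyclo[4.2.0]octa-1,3,5-trien-5-yl acetate F1 by four-electron electrocyclic closure of the photoenol. Heating F1 in the dark in oxygen-saturated toluene at 80–90 °C should reopen the four-membered ring in a conrotatory way with the hydroxyl turning outward, and oxygen should capture the ground-state dienol, so that the route is rejoined at 11.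

Step 4. n-BuLi may add to the ester carbonyl, the aryllithium may be protonated before the acyl shift, or the acyl transfer onto the crowded carbon may stall. The fallback builds the ketone by carbonyl addition and oxidation and sets out from 4. MOMCl and i-Pr2NEt in CH2Cl2 should give 2-bromo-4-methoxy-1-(methoxymethoxy)-3,5-dimethylbenzene F2. Bromine–lithium exchange (n-BuLi, THF, −78 °C) and addition to purchased 2,6-dimethoxybenzaldehyde should give the racemic carbinol (2,6-dimethoxyphenyl)[3-methoxy-6-(methoxymethoxy)-2,4-dimethylphenyl]methanol F3. Dess–Martin periodinane with NaHCO3 in CH2Cl2 should oxidise it to (2,6-dimethoxyphenyl)[3-methoxy-6-(methoxymethoxy)-2,4-dimethylphenyl]methanone F4. HCl in MeOH should release 2-(2,6-dimethoxybenzoyl)-4-methoxy-3,5-dimethylphenol F5, and Ac2O, Et3N and DMAP should acetylate it, rejoining the route at 9.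

Step 8. The benzylic acetate may be lost together with the aryl acetate, or cleavage of the aryl acetate may be incomplete at a crowded, ketone-flanked position. The fallback reverses the order of deprotection and acylation and sets out from 12. K2CO3 in MeOH at 0 °C should remove the aryl acetate to give 2-(2,6-dimethoxybenzoyl)-3-(hydroxymethyl)-4-methoxy-5-methylphenol F6. Lipase-catalysed transesterification (Candida antarctica lipase B, vinyl acetate, MTBE, rt) should then acetylate only the primary alcohol, leaving the hindered, hydrogen-bonded phenol free, which arrives at 14.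

**Further compounds**
F1 | step 5 | 7-(2,6-dimethoxyphenyl)-7-hydroxy-2-methoxy-3-methylbicyclo[4.2.0]octa-1,3,5-trien-5-yl acetate (racemic) | CC(=O)Oc1cc(C)c(OC)c2CC(O)(c3c(OC)cccc3OC)c12
F2 | step 4 | 2-bromo-4-methoxy-1-(methoxymethoxy)-3,5-dimethylbenzene | COCOc1cc(C)c(OC)c(C)c1Br
F3 | step 4 | (2,6-dimethoxyphenyl)[3-methoxy-6-(methoxymethoxy)-2,4-dimethylphenyl]methanol (racemic) | COCOc1cc(C)c(OC)c(C)c1C(O)c1c(OC)cccc1OC
F4 | step 4 | (2,6-dimethoxyphenyl)[3-methoxy-6-(methoxymethoxy)-2,4-dimethylphenyl]methanone | COCOc1cc(C)c(OC)c(C)c1C(=O)c1c(OC)cccc1OC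
F5 | step 4 | 2-(2,6-dimethoxybenzoyl)-4-methoxy-3,5-dimethylphenol | Oc1cc(C)c(OC)c(C)c1C(=O)c1c(OC)cccc1OC
F6 | step 8 | 2-(2,6-dimethoxybenzoyl)-3-(hydroxymethyl)-4-methoxy-5-methylphenol | Oc1cc(C)c(OC)c(CO)c1C(=O)c1c(OC)cccc1OC
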